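**Plan**

1. Atom labels: C1 (CH–OAc), C2 (CH2), C3 (carbinol carbon with isopropyl), C4 (ring-fusion CH), C5 (CH–O-aroyl), C6 (CH2), C7 (=C–CH3), C8 (=CH), C9 (CH2), C10 (quaternary C–CH3). The five-membered ring is C1–C2–C3–C4–C10, the seven-membered ring C4–C5–C6–C7–C8–C9–C10.
2. Retrosynthetic cuts: first the two ester C–O bonds, then C4–C10 and C9–C10 together (C10 becomes a diazo carbon, the seven-membered ring reverts to a benzene ring), then C1–C10 (ethyl addition), C2–C3 (allylation) and the aryl–C3 bond (Fries acylation).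
3. Enabling feature: C4–C5(O)–C6–C7(CH3)–C8–C9 has the substitution pattern of a 2-oxy-4-methylphenyl ring (C4 ipso, C5 oxygen-bearing ortho carbon, C7 para, C9 free ortho carbon). C10 lies between C4 and C9 and is also tied to C3 through C1–C2, so one carbenoid carbon can close the five-membered ring and enlarge the six-membered ring in a single event.
4. Forward order: m-cresol → ortho-acylphenol → allylation at C3 → silylene bridge from O3 to the aryl oxygen → methyl diazoketone → carbenoid step → C1 reduction and acetylation → unmasking of the C5 ketone → 1,6-reduction → C5 reduction → aroylation.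
5. Stereochemistry: C3 from a chiral allylsilane; C10 from C3 through the silylene bridge; C1 by hydride attack anti to the axial isopropyl group; C4 by equilibration to the trans-fused ketol; C5 by hydride delivery from the C3 hydroxyl.

Key step: step 8

Assumption: the (S,S) enantiomer of the allylchlorosilane is written for step 2; if its sense of induction with this ketone is the opposite, the equally available (R,R) enantiomer is used with no other change.

Azulene locants in the names: C1–C3 = 1–3, C4 = 3a, C5–C9 = 4–8, C10 = 8a.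

**Route**

Step 1
Reactants: 1 m-cresol; 2 isobutyryl chloride
Product: 4 1-(2-hydroxy-4-methylphenyl)-2-methylpropan-1-one, via m-cresyl isobutyrate 3 (not isolated)
Conditions: neat, 60 °C; then AlCl3 (1.5 equiv), 140 °C; aq. HCl
Reagents that add atoms: none
Why: O-acylation followed by Fries rearrangement, which at high temperature should deliver the acyl group to the position ortho to oxygen and para to methyl, where the product is held as an aluminium chelate.

Step 2
Reactants: 4 1-(2-hydroxy-4-methylphenyl)-2-methylpropan-1-one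
Product: 6 2-[(3R)-3-hydroxy-2-methylhex-5-en-3-yl]-5-methylphenol, via spirocyclic aminosilane adduct 5 (not isolated)
Conditions: (S,S)-allylchlorosilane reagent (1.5 equiv), CH2Cl2, 23 °C; then 1 M HCl, EtOAc, 0 °C
Reagents that add atoms: (3aS,7aS)-2-allyl-1,3-bis(4-bromobenzyl)-2-chloro-octahydro-1,3,2-benzodiazasilole, C=CC[Si]1(Cl)N(Cc2ccc(Br)cc2)[C@H]2CCCC[C@@H]2N1Cc1ccc(Br)cc1
Why: Enantioselective ketone allylation with a strained chiral allylchlorosilane, in which the phenol displaces chloride on silicon, the hindered ketone is bound intramolecularly and allyl is transferred through a closed chair transition state whose diamine backbone selects the carbonyl face and sets C3 as R.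

Step 3
Reactants: 6 2-[(3R)-3-hydroxy-2-methylhex-5-en-3-yl]-5-methylphenol
Product: 7 (4R)-2,2-di-tert-butyl-7-methyl-4-(propan-2-yl)-4-(prop-2-en-1-yl)-4H-1,3,2-benzodioxasiline
Conditions: t-Bu2Si(OTf)2, 2,6-lutidine, DMF, 0 to 50 °C
Reagents that add atoms: di-tert-butylsilyl bis(trifluoromethanesulfonate), CC(C)(C)[Si](OS(=O)(=O)C(F)(F)F)(OS(=O)(=O)C(F)(F)F)C(C)(C)C
Why: Silylene protection of the phenol and the tertiary hydroxyl as a six-membered ring, which should mask both O–H bonds against carbenoid insertion and hold O3 next to the aryl oxygen.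

Step 4
Reactants: 7 (4R)-2,2-di-tert-butyl-7-methyl-4-(propan-2-yl)-4-(prop-2-en-1-yl)-4H-1,3,2-benzodioxasiline
Product: 9 [(4R)-2,2-di-tert-butyl-7-methyl-4-(propan-2-yl)-4H-1,3,2-benzodioxasilin-4-yl]acetaldehyde, via ozonide 8 (not isolated)
Conditions: O3, CH2Cl2, −78 °C (indicator end point); then PPh3, −78 °C to rt
Reagents that add atoms: ozone, O=[O+][O-]
Why: Ozonolysis with reductive work-up, in which the terminal alkene should react far faster than the silylated arene.

Step 5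
Reactants: 9 [(4R)-2,2-di-tert-butyl-7-methyl-4-(propan-2-yl)-4H-1,3,2-benzodioxasilin-4-yl]acetaldehyde
Product: 10 1-[(4R)-2,2-di-tert-butyl-7-methyl-4-(propan-2-yl)-4H-1,3,2-benzodioxasilin-4-yl]butan-2-ol (both carbinol epimers)
Conditions: EtMgBr, THF, −78 to 0 °C; aq. NH4Cl
Reagents that add atoms: ethylmagnesium bromide, CC[Mg]Br
Why: Grignard addition to the aldehyde forms the C1–C10 bond, and the new carbinol centre needs no control because it is oxidised in the next step.

Step 6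
Reactants: 10 1-[(4R)-2,2-di-tert-butyl-7-methyl-4-(propan-2-yl)-4H-1,3,2-benzodioxasilin-4-yl]butan-2-ol
Product: 11 1-[(4R)-2,2-di-tert-butyl-7-methyl-4-(propan-2-yl)-4H-1,3,2-benzodioxasilin-4-yl]butan-2-one
Conditions: DMP (1,1,1-triacetoxy-1,2-benziodoxol-3-one), NaHCO3, CH2Cl2, rt
Reagents that add atoms: none
Why: Dess–Martin oxidation under buffered, non-basic conditions should give the β-silyloxy ketone without elimination.

Step 7
Reactants: 11 1-[(4R)-2,2-di-tert-butyl-7-methyl-4-(propan-2-yl)-4H-1,3,2-benzodioxasilin-4-yl]butan-2-one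
Product: 13 3-diazo-1-[(4R)-2,2-di-tert-butyl-7-methyl-4-(propan-2-yl)-4H-1,3,2-benzodioxasilin-4-yl]butan-2-one, via trifluoroacetyl diketone 12 (not isolated)
Conditions: LiN(SiMe3)2, THF, −78 °C; CF3CO2CH2CF3; then MsN3, Et3N, H2O, MeCN, rt
Reagents that add atoms: methanesulfonyl azide, CS(=O)(=O)N=[N+]=[N-]; 2,2,2-trifluoroethyl trifluoroacetate, O=C(OCC(F)(F)F)C(F)(F)F (its atoms remain only in 12)
Why: Deacylative (Regitz-type) diazo transfer, in which the kinetic enolate should form at the ethyl CH2 because the other α-CH2 is neopentylic, C-trifluoroacetylation activates that carbon and MsN3 transfers N2 with loss of the trifluoroacetyl group.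

Step 8
Reactants: 13 3-diazo-1-[(4R)-2,2-di-tert-butyl-7-methyl-4-(propan-2-yl)-4H-1,3,2-benzodioxasilin-4-yl]butan-2-one
Product: 15 (3R,8aR)-3,4-[(di-tert-butylsilanediyl)bis(oxy)]-6,8a-dimethyl-3-(propan-2-yl)-3,8a-dihydroazulen-1(2H)-one, via norcaradiene 14 (not isolated)
Conditions: Rh2(OAc)4 (1 mol %), CH2Cl2, 40 °C, slow addition of 13
Reagents that add atoms: none
Why: Rh2(OAc)4 expels N2 from 13 to give an electrophilic rhodium carbenoid at C10, which adds across the ipso–ortho π bond C4–C9 in cyclopropanation mode (forming C4–C10 and C9–C10) to give norcaradiene 14, and this opens by thermal disrotatory 6π electrocyclic cleavage of C4–C9 to cycloheptatriene 15. The closest known reaction type is the intramolecular Buchner reaction of 2-diazo-5-aryl-3-ketones to 8a-methyl-3,8a-dihydroazulen-1(2H)-ones. The five-membered ring C1–C2–C3–C4–C10 closes by [2+1] addition of the tethered carbenoid, and the seven-membered ring arises by enlargement of the benzene ring through the electrocyclic opening, not by a separate cyclisation. The only new stereocentre, C10, is controlled by C3 through the silylene: O3 is held in the arene plane beside the aryl oxygen, so the C2 chain and the isopropyl group lie on opposite faces and the carbenoid can reach only the face that places the C10 methyl cis to O3 (8aR from 3R). The step needs attack at C9 and not C5, which the bridge and the silyloxy group on C5 secure, and it needs cycloaddition to outrun 1,5 C–H insertion at the isopropyl methine and 1,2-hydride shift from the carbenoid methyl, which the electron-rich arene and the acetate-ligated dirhodium catalyst should favour.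

Step 9
Reactants: 15 (3R,8aR)-3,4-[(di-tert-butylsilanediyl)bis(oxy)]-6,8a-dimethyl-3-(propan-2-yl)-3,8a-dihydroazulen-1(2H)-one
Product: 16 (1S,3R,8aR)-3,4-[(di-tert-butylsilanediyl)bis(oxy)]-6,8a-dimethyl-3-(propan-2-yl)-1,2,3,8a-tetrahydroazulen-1-ol
Conditions: NaBH4, MeOH/THF, −20 °C
Reagents that add atoms: none
Why: Borohydride reduction of the cyclopentanone, in which the six-membered silylene ring forces the C3 isopropyl group into a pseudo-axial position 1,3 to the carbonyl, so hydride should enter anti to it and set the C1 oxygen trans to the C10 methyl (1S).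

Step 10
Reactants: 16 (1S,3R,8aR)-3,4-[(di-tert-butylsilanediyl)bis(oxy)]-6,8a-dimethyl-3-(propan-2-yl)-1,2,3,8a-tetrahydroazulen-1-ol
Product: 17 (1S,3R,8aR)-3,4-[(di-tert-butylsilanediyl)bis(oxy)]-6,8a-dimethyl-3-(propan-2-yl)-1,2,3,8a-tetrahydroazulen-1-yl acetate
Conditions: Ac2O, pyridine, DMAP, CH2Cl2, rt
Reagents that add atoms: acetic anhydride, CC(=O)OC(C)=O
Why: DMAP-catalysed acetylation of the only free hydroxyl, installed before the C5 oxygen is unmasked so that the two ester positions never compete.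

Step 11
Reactants: 17 (1S,3R,8aR)-3,4-[(di-tert-butylsilanediyl)bis(oxy)]-6,8a-dimethyl-3-(propan-2-yl)-1,2,3,8a-tetrahydroazulen-1-yl acetate
Product: 19 (1S,3R,3aR,8aR)-3-hydroxy-6,8a-dimethyl-4-oxo-3-(propan-2-yl)-1,2,3,3a,4,8a-hexahydroazulen-1-yl acetate, via cis-fused C4 epimer 18 (not isolated)
Conditions: Bu4NF, AcOH, THF, 0 °C to rt; then DBU (0.2 equiv), toluene, rt
Reagents that add atoms: none
Why: Buffered fluoride cleavage of the silyl enol ether and the tertiary silyl ether releases the C5 dienone without acid, and base equilibration of the ketone α-carbon C4 should favour the trans-fused epimer, in which C5 lies anti to the isopropyl group and the C3 hydroxyl can hydrogen-bond to the C5 carbonyl.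

Step 12
Reactants: 19 (1S,3R,3aR,8aR)-3-hydroxy-6,8a-dimethyl-4-oxo-3-(propan-2-yl)-1,2,3,3a,4,8a-hexahydroazulen-1-yl acetate
Product: 20 (1S,3R,3aR,8aR)-3-hydroxy-6,8a-dimethyl-4-oxo-3-(propan-2-yl)-1,2,3,3a,4,5,8,8a-octahydroazulen-1-yl acetate
Conditions: [(Ph3P)CuH]6, H2O, degassed toluene/THF, rt
Reagents that add atoms: none
Why: Copper hydride conjugate reduction in the 1,6-mode, in which the methyl group on the β-carbon C7 should steer hydride to the δ-carbon C9 and kinetic protonation of the copper dienolate at the α-carbon C6 leaves the C7=C8 double bond out of conjugation.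

Step 13
Reactants: 20 (1S,3R,3aR,8aR)-3-hydroxy-6,8a-dimethyl-4-oxo-3-(propan-2-yl)-1,2,3,3a,4,5,8,8a-octahydroazulen-1-yl acetate
Product: 21 (1S,3R,3aS,4S,8aR)-3,4-dihydroxy-6,8a-dimethyl-3-(propan-2-yl)-1,2,3,3a,4,5,8,8a-octahydroazulen-1-yl acetate
Conditions: Me4NBH(OAc)3, MeCN/AcOH, −25 °C
Reagents that add atoms: none
Why: Evans–Saksena hydroxyl-directed reduction, in which the C3 hydroxyl binds boron and delivers hydride through a chair transition state to the carbonyl face on its own side, which should give the equatorial C5 alcohol (4S) with H5 anti to H4.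

Step 14
Reactants: 22 4-hydroxybenzoic acid
Product: 24 4-[(tert-butyldimethylsilyl)oxy]benzoic acid, via bis-silylated ester 23 (not isolated)
Conditions: TBSCl, imidazole, DMF, rt; then AcOH/THF/H2O, rt
Reagents that add atoms: tert-butyldimethylsilyl chloride, CC(C)(C)[Si](C)(C)Cl
Why: Silylation of phenol and acid followed by selective hydrolysis of the much more labile silyl ester leaves the phenol protected.

Step 15
Reactants: 21 (1S,3R,3aS,4S,8aR)-3,4-dihydroxy-6,8a-dimethyl-3-(propan-2-yl)-1,2,3,3a,4,5,8,8a-octahydroazulen-1-yl acetate; 24 4-[(tert-butyldimethylsilyl)oxy]benzoic acid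
Product: 25 (1S,3R,3aS,4S,8aR)-1-(acetyloxy)-3-hydroxy-6,8a-dimethyl-3-(propan-2-yl)-1,2,3,3a,4,5,8,8a-octahydroazulen-4-yl 4-[(tert-butyldimethylsilyl)oxy]benzoate
Conditions: DCC, DMAP, CH2Cl2, rt
Reagents that add atoms: none
Why: Steglich esterification should acylate the secondary C5 hydroxyl and leave the tertiary C3 hydroxyl untouched.

Step 16
Reactants: 25 (1S,3R,3aS,4S,8aR)-1-(acetyloxy)-3-hydroxy-6,8a-dimethyl-3-(propan-2-yl)-1,2,3,3a,4,5,8,8a-octahydroazulen-4-yl 4-[(tert-butyldimethylsilyl)oxy]benzoate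
Product: 26 (1S,3R,3aS,4S,8aR)-1-(acetyloxy)-3-hydroxy-6,8a-dimethyl-3-(propan-2-yl)-1,2,3,3a,4,5,8,8a-octahydroazulen-4-yl 4-hydroxybenzoate
Conditions: Bu4NF, AcOH, THF, 0 °C
Reagents that add atoms: none
Why: Buffered fluoride cleavage of the aryl silyl ether should free the phenol without touching the acetate or the benzoate.

**Compound list**

1 | m-cresol | Cc1cccc(O)c1 | starting material
2 | isobutyryl chloride | CC(C)C(Cl)=O | starting material
3 | m-cresyl isobutyrate | CC(C)C(=O)Oc1cccc(C)c1 | intermediate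
4 | 1-(2-hydroxy-4-methylphenyl)-2-methylpropan-1-one | CC(C)C(=O)c1ccc(C)cc1O | intermediate
5 | spirocyclic aminosilane adduct (allylation product held as cyclic silyl ether; Si bonded to phenol O, tertiary O and both diamine N) | C=CC[C@]1(C(C)C)O[Si]2(Oc3cc(C)ccc31)N(Cc1ccc(Br)cc1)[C@H]1CCCC[C@@H]1N2Cc1ccc(Br)cc1 | intermediate
6 | 2-[(3R)-3-hydroxy-2-methylhex-5-en-3-yl]-5-methylphenol | C=CC[C@@](O)(C(C)C)c1ccc(C)cc1O | intermediate
7 | (4R)-2,2-di-tert-butyl-7-methyl-4-(propan-2-yl)-4-(prop-2-en-1-yl)-4H-1,3,2-benzodioxasiline | C=CC[C@]1(C(C)C)O[Si](C(C)(C)C)(C(C)(C)C)Oc2cc(C)ccc21 | intermediate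
8 | ozonide of 7 (3-substituted 1,2,4-trioxolane) | O1OC(C[C@]2(C(C)C)O[Si](C(C)(C)C)(C(C)(C)C)Oc3cc(C)ccc32)OC1 | intermediate
9 | [(4R)-2,2-di-tert-butyl-7-methyl-4-(propan-2-yl)-4H-1,3,2-benzodioxasilin-4-yl]acetaldehyde | O=CC[C@]1(C(C)C)O[Si](C(C)(C)C)(C(C)(C)C)Oc2cc(C)ccc21 | intermediate
10 | 1-[(4R)-2,2-di-tert-butyl-7-methyl-4-(propan-2-yl)-4H-1,3,2-benzodioxasilin-4-yl]butan-2-ol (both carbinol epimers) | CCC(O)C[C@]1(C(C)C)O[Si](C(C)(C)C)(C(C)(C)C)Oc2cc(C)ccc21 | intermediate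
11 | 1-[(4R)-2,2-di-tert-butyl-7-methyl-4-(propan-2-yl)-4H-1,3,2-benzodioxasilin-4-yl]butan-2-one | CCC(=O)C[C@]1(C(C)C)O[Si](C(C)(C)C)(C(C)(C)C)Oc2cc(C)ccc21 | intermediate
12 | 1,1,1-trifluoro-3-methyl-5-[(4R)-2,2-di-tert-butyl-7-methyl-4-(propan-2-yl)-4H-1,3,2-benzodioxasilin-4-yl]pentane-2,4-dione | CC(C(=O)C(F)(F)F)C(=O)C[C@]1(C(C)C)O[Si](C(C)(C)C)(C(C)(C)C)Oc2cc(C)ccc21 | intermediate
13 | 3-diazo-1-[(4R)-2,2-di-tert-butyl-7-methyl-4-(propan-2-yl)-4H-1,3,2-benzodioxasilin-4-yl]butan-2-one | CC(=[N+]=[N-])C(=O)C[C@]1(C(C)C)O[Si](C(C)(C)C)(C(C)(C)C)Oc2cc(C)ccc21 | intermediate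
14 | norcaradiene valence isomer of 15 (cyclopropane C4–C9–C10 closed) | O=C1C[C@@]2(O[Si](C(C)(C)C)(C(C)(C)C)OC3=CC(C)=C[C@@H]4[C@]1(C)[C@]234)C(C)C | intermediate
15 | (3R,8aR)-3,4-[(di-tert-butylsilanediyl)bis(oxy)]-6,8a-dimethyl-3-(propan-2-yl)-3,8a-dihydroazulen-1(2H)-one | O=C1C[C@@]2(O[Si](C(C)(C)C)(C(C)(C)C)OC3=C2[C@@]1(C)C=CC(C)=C3)C(C)C | intermediate
16 | (1S,3R,8aR)-3,4-[(di-tert-butylsilanediyl)bis(oxy)]-6,8a-dimethyl-3-(propan-2-yl)-1,2,3,8a-tetrahydroazulen-1-ol | O[C@H]1C[C@@]2(O[Si](C(C)(C)C)(C(C)(C)C)OC3=C2[C@@]1(C)C=CC(C)=C3)C(C)C | intermediate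
17 | (1S,3R,8aR)-3,4-[(di-tert-butylsilanediyl)bis(oxy)]-6,8a-dimethyl-3-(propan-2-yl)-1,2,3,8a-tetrahydroazulen-1-yl acetate | CC(=O)O[C@H]1C[C@@]2(O[Si](C(C)(C)C)(C(C)(C)C)OC3=C2[C@@]1(C)C=CC(C)=C3)C(C)C | intermediate
18 | (1S,3R,3aS,8aR)-3-hydroxy-6,8a-dimethyl-4-oxo-3-(propan-2-yl)-1,2,3,3a,4,8a-hexahydroazulen-1-yl acetate (cis-fused) | CC(=O)O[C@H]1C[C@@](O)(C(C)C)[C@H]2C(=O)C=C(C)C=C[C@@]12C | intermediate
19 | (1S,3R,3aR,8aR)-3-hydroxy-6,8a-dimethyl-4-oxo-3-(propan-2-yl)-1,2,3,3a,4,8a-hexahydroazulen-1-yl acetate (trans-fused) | CC(=O)O[C@H]1C[C@@](O)(C(C)C)[C@@H]2C(=O)C=C(C)C=C[C@@]12C | intermediate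
20 | (1S,3R,3aR,8aR)-3-hydroxy-6,8a-dimethyl-4-oxo-3-(propan-2-yl)-1,2,3,3a,4,5,8,8a-octahydroazulen-1-yl acetate | CC(=O)O[C@H]1C[C@@](O)(C(C)C)[C@@H]2C(=O)CC(C)=CC[C@@]12C | intermediate
21 | (1S,3R,3aS,4S,8aR)-3,4-dihydroxy-6,8a-dimethyl-3-(propan-2-yl)-1,2,3,3a,4,5,8,8a-octahydroazulen-1-yl acetate | CC(=O)O[C@H]1C[C@@](O)(C(C)C)[C@@H]2[C@@H](O)CC(C)=CC[C@@]12C | intermediate
22 | 4-hydroxybenzoic acid | O=C(O)c1ccc(O)cc1 | starting material
23 | tert-butyldimethylsilyl 4-[(tert-butyldimethylsilyl)oxy]benzoate | CC(C)(C)[Si](C)(C)OC(=O)c1ccc(O[Si](C)(C)C(C)(C)C)cc1 | intermediate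
24 | 4-[(tert-butyldimethylsilyl)oxy]benzoic acid | CC(C)(C)[Si](C)(C)Oc1ccc(C(=O)O)cc1 | intermediate
25 | (1S,3R,3aS,4S,8aR)-1-(acetyloxy)-3-hydroxy-6,8a-dimethyl-3-(propan-2-yl)-1,2,3,3a,4,5,8,8a-octahydroazulen-4-yl 4-[(tert-butyldimethylsilyl)oxy]benzoate | CC(=O)O[C@H]1C[C@@](O)(C(C)C)[C@@H]2[C@@H](OC(=O)c3ccc(O[Si](C)(C)C(C)(C)C)cc3)CC(C)=CC[C@@]12C | intermediate
26 | (1S,3R,3aS,4S,8aR)-1-(acetyloxy)-3-hydroxy-6,8a-dimethyl-3-(propan-2-yl)-1,2,3,3a,4,5,8,8a-octahydroazulen-4-yl 4-hydroxybenzoate | CC(=O)O[C@H]1C[C@@](O)(C(C)C)[C@@H]2[C@@H](OC(=O)c3ccc(O)cc3)CC(C)=CC[C@@]12C | target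

**Step count**

Total: 16 steps. Longest linear sequence: 15 steps (steps 1–13, 15 and 16); step 14 is a one-step side branch.

**Steps most likely to fail**

Step 8. The carbenoid held by the silylene ring may reach the ipso–ortho bond less easily than an open chain, so that insertion into the isopropyl C–H bond or hydride shift from the carbenoid methyl outruns cycloaddition. The fallback releases the bridge before the carbenoid step. From 13, Bu4NF/AcOH should remove the silylene to give (5R)-2-diazo-5-hydroxy-5-(2-hydroxy-4-methylphenyl)-6-methylheptan-3-one F1. N-(trimethylsilyl)imidazole should then silylate both hydroxyls to give (5R)-2-diazo-6-methyl-5-[4-methyl-2-(trimethylsilyloxy)phenyl]-5-(trimethylsilyloxy)heptan-3-one F2. Rh2(OAc)4, or Cu(MeCN)4PF6 with a bisoxazoline ligand matched to C3, should convert F2 into (3R,8aR)-6,8a-dimethyl-3-(propan-2-yl)-3,4-bis(trimethylsilyloxy)-3,8a-dihydroazulen-1(2H)-one F3; the face preference then rests on the isopropyl group lying away from the ortho silyloxy group. LiBH4 in THF should give (1S,3R,8aR)-6,8a-dimethyl-3-(propan-2-yl)-3,4-bis(trimethylsilyloxy)-1,2,3,8a-tetrahydroazulen-1-ol F4, and Ac2O/pyridine/DMAP its acetate, (1S,3R,8aR)-6,8a-dimethyl-3-(propan-2-yl)-3,4-bis(trimethylsilyloxy)-1,2,3,8a-tetrahydroazulen-1-yl acetate F5. Bu4NF/AcOH followed by DBU, as in step 11, returns to 19.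

Step 11. The equilibrium may not lie far enough on the side of the trans-fused epimer, or the base may start retro-aldol cleavage of the C3–C4 bond. The fallback sets C4 kinetically under control of the ring instead of thermodynamically. From 17, the silyl enol ether is protonated at C4 with dilute acid (0.1 M HCl in wet THF, 0 °C) while the O3–Si–O5 ring is still closed. The six-membered ring should then keep C5 cis to O3, which places H4 trans to the C10 methyl. Water opens the silyloxocarbenium ion to (1S,3R,3aR,8aR)-3-{[di-tert-butyl(hydroxy)silyl]oxy}-6,8a-dimethyl-4-oxo-3-(propan-2-yl)-1,2,3,3a,4,8a-hexahydroazulen-1-yl acetate F6. Bu4NF/AcOH removes the silanol residue and returns to 19 without exposure to base.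

Step 12. Hydride may add at C7 in the 1,4-mode, or the β,γ-unsaturated ketone may slip into conjugation and be reduced further. The fallback reduces the ketone first and the diene afterwards. From 19, hydroxyl-directed 1,2-reduction with Me4NBH(OAc)3 should give (1S,3R,3aS,4S,8aR)-3,4-dihydroxy-6,8a-dimethyl-3-(propan-2-yl)-1,2,3,3a,4,8a-hexahydroazulen-1-yl acetate F7. Esterification with 24 (DCC, DMAP) should give (1S,3R,3aS,4S,8aR)-1-(acetyloxy)-3-hydroxy-6,8a-dimethyl-3-(propan-2-yl)-1,2,3,3a,4,8a-hexahydroazulen-4-yl 4-[(tert-butyldimethylsilyl)oxy]benzoate F8. 1,4-Hydrogenation of the cisoid C6=C7–C8=C9 diene with (naphthalene)Cr(CO)3 and H2 in acetone at 45 °C should add hydrogen at C6 and C9 and leave C7=C8, which returns to 25.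

**Further compounds**

F1 | step 8 | (5R)-2-diazo-5-hydroxy-5-(2-hydroxy-4-methylphenyl)-6-methylheptan-3-one | CC(=[N+]=[N-])C(=O)C[C@@](O)(C(C)C)c1ccc(C)cc1O
F2 | step 8 | (5R)-2-diazo-6-methyl-5-[4-methyl-2-(trimethylsilyloxy)phenyl]-5-(trimethylsilyloxy)heptan-3-one | CC(=[N+]=[N-])C(=O)C[C@@](O[Si](C)(C)C)(C(C)C)c1ccc(C)cc1O[Si](C)(C)C
F3 | step 8 | (3R,8aR)-6,8a-dimethyl-3-(propan-2-yl)-3,4-bis(trimethylsilyloxy)-3,8a-dihydroazulen-1(2H)-one | O=C1C[C@@](O[Si](C)(C)C)(C(C)C)C2=C(O[Si](C)(C)C)C=C(C)C=C[C@@]12C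
F4 | step 8 | (1S,3R,8aR)-6,8a-dimethyl-3-(propan-2-yl)-3,4-bis(trimethylsilyloxy)-1,2,3,8a-tetrahydroazulen-1-ol | O[C@H]1C[C@@](O[Si](C)(C)C)(C(C)C)C2=C(O[Si](C)(C)C)C=C(C)C=C[C@@]12C
F5 | step 8 | (1S,3R,8aR)-6,8a-dimethyl-3-(propan-2-yl)-3,4-bis(trimethylsilyloxy)-1,2,3,8a-tetrahydroazulen-1-yl acetate | CC(=O)O[C@H]1C[C@@](O[Si](C)(C)C)(C(C)C)C2=C(O[Si](C)(C)C)C=C(C)C=C[C@@]12C
F6 | step 11 | (1S,3R,3aR,8aR)-3-{[di-tert-butyl(hydroxy)silyl]oxy}-6,8a-dimethyl-4-oxo-3-(propan-2-yl)-1,2,3,3a,4,8a-hexahydroazulen-1-yl acetate | CC(=O)O[C@H]1C[C@@](O[Si](O)(C(C)(C)C)C(C)(C)C)(C(C)C)[C@@H]2C(=O)C=C(C)C=C[C@@]12C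
F7 | step 12 | (1S,3R,3aS,4S,8aR)-3,4-dihydroxy-6,8a-dimethyl-3-(propan-2-yl)-1,2,3,3a,4,8a-hexahydroazulen-1-yl acetate | CC(=O)O[C@H]1C[C@@](O)(C(C)C)[C@@H]2[C@@H](O)C=C(C)C=C[C@@]12C
F8 | step 12 | (1S,3R,3aS,4S,8aR)-1-(acetyloxy)-3-hydroxy-6,8a-dimethyl-3-(propan-2-yl)-1,2,3,3a,4,8a-hexahydroazulen-4-yl 4-[(tert-butyldimethylsilyl)oxy]benzoate | CC(=O)O[C@H]1C[C@@](O)(C(C)C)[C@@H]2[C@@H](OC(=O)c3ccc(O[Si](C)(C)C(C)(C)C)cc3)C=C(C)C=C[C@@]12C
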